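**Retrosynthetic overview**
1. The O–O bridge between C2 and C5 is taken off as singlet oxygen (retro-[4+2]), leaving bicyclo[4.2.0]octa-2,4-diene 33. The γ-pyrone (ring C) is cut back to the C7 aldehyde 26 and the dianion of ketoester 27.
2. The strategy rests on ring B: its diene C2(H)=C3(Me)–C4(H)=C5(Me) is two propyne units joined head to tail across the C1=C6 bond of a cyclobutene. C3–C4, C1–C2 and C5–C6 are therefore made in one rhodium-catalysed [2+2+2] step on cyclobutene ester 20.
3. Cyclobutene 20 (ring A, C7 and C8 stereocentres) comes from a dichloroketene [2+2] with silylated tiglyl alcohol (cis methyls from the E-alkene), dechlorination, enol triflate/methyl coupling, oxidation, and resolution as an oxazolidinone imide.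
4. Ring order: ring A (step 2), ring B (step 11), pyrone ring C (step 16), peroxide ring D (step 18).

Key step: step 11

Remark on the chemistry: compounds 5–13 and 15 are racemic with fixed relative configuration and are named and drawn as the enantiomer carried on after steps 8–9; locants C1–C8 are those of core 24 (C1 methylated ring-fusion carbon, C6 ring-fusion CH, C7 ester/pyrone carbon, C8 CHMe).

**Step 1**
Reactants: 1 (E)-2-methylbut-2-en-1-ol (tiglyl alcohol)
Product: 2 tert-butyl{[(2E)-2-methylbut-2-en-1-yl]oxy}diphenylsilane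
Conditions: TBDPSCl, imidazole, DMF, 0 °C → rt
Reagents that add atoms: tert-butyl(chloro)diphenylsilane, CC(C)(C)[Si](Cl)(c1ccccc1)c1ccccc1
Why: Imidazole-promoted silylation of a primary alcohol; the bulky silyl group makes the ether oxygen a poor nucleophile toward the ketene of step 2 and gives the small later intermediates mass and a chromophore.

**Step 2**
Reactants: 2 tert-butyl{[(2E)-2-methylbut-2-en-1-yl]oxy}diphenylsilane; 3 trichloroacetyl chloride
Product: 5 rac-(3R,4S)-3-{[tert-butyl(diphenyl)silyl]oxymethyl}-2,2-dichloro-3,4-dimethylcyclobutan-1-one, via dichloroketene 4 (not isolated)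
Conditions: 3 (slow addition), Zn–Cu couple, Et2O/DME, rt
Reagents that add atoms: none
Why: Thermal [2+2] ketene–alkene cycloaddition, suprafacial on the alkene so that the cis methyls of the E-alkene become the cis 3,4-methyls, with the ketene carbonyl carbon bonding to the less substituted CHMe carbon as is usual for trisubstituted alkenes.

**Step 3**
Reactants: 5 rac-(3R,4S)-3-{[tert-butyl(diphenyl)silyl]oxymethyl}-2,2-dichloro-3,4-dimethylcyclobutan-1-one
Product: 7 rac-(2S,3R)-3-{[tert-butyl(diphenyl)silyl]oxymethyl}-2,3-dimethylcyclobutan-1-one, via monochloroketone 6 (not isolated)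
Conditions: Zn dust, NH4Cl, MeOH, rt
Reagents that add atoms: none
Why: Zinc-mediated reductive dehalogenation of an α,α-dichloroketone through zinc enolates, run near neutrality so that the CHMe centre next to the carbonyl (which carries the cis-methyl relationship) should not epimerise.

**Step 4**
Reactants: 7 rac-(2S,3R)-3-{[tert-butyl(diphenyl)silyl]oxymethyl}-2,3-dimethylcyclobutan-1-one
Product: 9 rac-(3R,4S)-3-{[tert-butyl(diphenyl)silyl]oxymethyl}-3,4-dimethylcyclobut-1-en-1-yl trifluoromethanesulfonate, via potassium enolate 8 (not isolated)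
Conditions: KN(SiMe3)2, THF, −78 °C; PhNTf2, −78 → 0 °C
Reagents that add atoms: N-phenylbis(trifluoromethanesulfonimide), O=S(=O)(N(c1ccccc1)S(=O)(=O)C(F)(F)F)C(F)(F)F
Why: Kinetic deprotonation by the bulky amide at the CH2 and not at the CHMe, then enolate O-sulfonylation (enol triflate formation), which places the future double bond next to the quaternary carbon and leaves both stereocentres untouched.

**Step 5**
Reactants: 9 rac-(3R,4S)-3-{[tert-butyl(diphenyl)silyl]oxymethyl}-3,4-dimethylcyclobut-1-en-1-yl trifluoromethanesulfonate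
Product: 10 rac-tert-butyl{[(1R,4R)-1,3,4-trimethylcyclobut-2-en-1-yl]methoxy}diphenylsilane
Conditions: MeMgBr, Fe(acac)3 (5 mol%), THF/NMP, −30 °C
Reagents that add atoms: methylmagnesium bromide, C[Mg]Br
Why: Iron-catalysed Kumada-type cross-coupling of an alkenyl triflate with a methyl Grignard reagent, fast at low temperature and without effect on the silyl ether or the sp3 centres.

**Step 6**
Reactants: 10 rac-tert-butyl{[(1R,4R)-1,3,4-trimethylcyclobut-2-en-1-yl]methoxy}diphenylsilane
Product: 11 rac-[(1R,4R)-1,3,4-trimethylcyclobut-2-en-1-yl]methanol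
Conditions: Bu4NF, THF, 0 °C → rt
Reagents that add atoms: none
Why: Fluoride-induced Si–O cleavage (desilylation) under conditions that do not touch the cyclobutene.

**Step 7**
Reactants: 11 rac-[(1R,4R)-1,3,4-trimethylcyclobut-2-en-1-yl]methanol
Product: 13 rac-(1R,4R)-1,3,4-trimethylcyclobut-2-ene-1-carboxylic acid, via aldehyde 12 (not isolated)
Conditions: TEMPO (cat.), PhI(OAc)2, MeCN/H2O 1:1, rt
Reagents that add atoms: water, O
Why: Oxoammonium (TEMPO) oxidation of a primary alcohol through the aldehyde hydrate to the acid, a method that tolerates trisubstituted alkenes; the quaternary α-carbon cannot epimerise.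

**Step 8**
Reactants: 13 rac-(1R,4R)-1,3,4-trimethylcyclobut-2-ene-1-carboxylic acid; 14 (4S)-4-benzyl-1,3-oxazolidin-2-one
Product: 17 (4S)-4-benzyl-3-[(1R,4R)-1,3,4-trimethylcyclobut-2-ene-1-carbonyl]-1,3-oxazolidin-2-one, via acid chloride 15 (not isolated), via lithium oxazolidinide 16 (not isolated)
Conditions: 13, (COCl)2, DMF (cat.), CH2Cl2, 0 °C, evaporate; 14, n-BuLi, THF, −78 °C, then 15, −78 → 0 °C; separation on SiO2
Reagents that add atoms: none
Why: N-acylation of the lithiated Evans oxazolidinone by the acid chloride (resolution through covalent diastereomers) should give 17 and its (1S,4S)-acyl diastereomer, to be parted by chromatography or crystallisation, with the configuration of 17 to be secured by X-ray analysis against the known auxiliary centre.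

**Step 9**
Reactants: 17 (4S)-4-benzyl-3-[(1R,4R)-1,3,4-trimethylcyclobut-2-ene-1-carbonyl]-1,3-oxazolidin-2-one
Product: 19 (1R,4R)-1,3,4-trimethylcyclobut-2-ene-1-carboxylic acid, via lithium peroxycarboxylate 18 (not isolated)
Conditions: LiOH, H2O2, THF/H2O, 0 °C; Na2SO3 aq; HCl to pH 3
Reagents that add atoms: hydrogen peroxide, OO
Why: Evans hydroperoxide cleavage, in which LiOOH attacks the exocyclic imide carbonyl even when it is hindered, followed by sulfite reduction of the peroxycarboxylate while the medium is still basic so that the alkene is not epoxidised.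

**Step 10**
Reactants: 19 (1R,4R)-1,3,4-trimethylcyclobut-2-ene-1-carboxylic acid
Product: 20 methyl (1R,4R)-1,3,4-trimethylcyclobut-2-ene-1-carboxylate
Conditions: MeI, K2CO3, DMF, rt
Reagents that add atoms: iodomethane, CI
Why: SN2 O-alkylation of the carboxylate, which suits a hindered acid better than Fischer esterification and keeps the acid-labile cyclobutene away from acid.

**Step 11**
Reactants: 20 methyl (1R,4R)-1,3,4-trimethylcyclobut-2-ene-1-carboxylate; 21 propyne (2 equiv consumed, fed in excess)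
Product: 24 methyl (1R,6R,7S,8R)-1,3,5,7,8-pentamethylbicyclo[4.2.0]octa-2,4-diene-7-carboxylate, via rhodacyclopentadiene 22 (not isolated), via rhodacycloheptadiene 23 (not isolated)
Conditions: [Rh(cod)2]BF4 (10 mol%), (R)-H8-BINAP (10 mol%; the (S)-ligand also to be tried for the matched pairing), H2 then Ar to remove cod, CH2Cl2, rt; propyne in CH2Cl2 by syringe pump
Reagents that add atoms: none
Why: Proposed new method: two propynes should couple oxidatively on the monovalent rhodium–bisphosphine cation to the 2,4-dimethylrhodacyclopentadiene 22 (head to tail, methyls kept apart, C3–C4 formed), the strained C=C of 20 should insert into the unhindered Rh–CH bond with its methylated carbon bonding to carbon (C1–C2) and rhodium going to the CH carbon, and C(sp3)–C(sp2) reductive elimination from the trivalent rhodacycloheptadiene 23 should form C5–C6 and release 24; the closest known reactions are the [Rh(cod)2]BF4–bisphosphine and CpCo(CO)2 [2+2+2] cycloadditions of diynes or of two alkynes with an alkene to cyclohexa-1,3-dienes. Ring B is closed by that reductive elimination, a contraction of the seven-membered metallacycle to the six-membered carbocycle. C1 and C6 are set cis by the syn addition of carbon and rhodium across the alkene and are placed by the C7 and C8 stereocentres: the metallacycle should add to the cyclobutene face that carries CO2Me and H, away from the two cis methyls, helped by binding of the ester carbonyl to the cationic metal. In 23 the rhodium-bearing C6 lies between the quaternary C1 and C7, so no β-hydrogen is on hand and the open-chain triene exit of alkene [2+2+2] reactions is shut. The step needs cross-selectivity over propyne cyclotrimerisation (low standing propyne concentration, strain release on insertion), head-to-tail pairing and a single insertion sense (both steric), and any ring-fusion epimer can be equilibrated thermally through the cyclooctatriene.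

**Step 12**
Reactants: 24 methyl (1R,6R,7S,8R)-1,3,5,7,8-pentamethylbicyclo[4.2.0]octa-2,4-diene-7-carboxylate
Product: 25 [(1R,6R,7S,8R)-1,3,5,7,8-pentamethylbicyclo[4.2.0]octa-2,4-dien-7-yl]methanol
Conditions: LiAlH4, Et2O, 0 °C
Reagents that add atoms: none
Why: Hydride reduction of the ester to the neopentyl-type alcohol; the ester is not conjugated with the diene, so the diene and all four stereocentres are left alone.

**Step 13**
Reactants: 25 [(1R,6R,7S,8R)-1,3,5,7,8-pentamethylbicyclo[4.2.0]octa-2,4-dien-7-yl]methanol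
Product: 26 (1R,6R,7S,8R)-1,3,5,7,8-pentamethylbicyclo[4.2.0]octa-2,4-diene-7-carbaldehyde
Conditions: Dess–Martin periodinane, NaHCO3, CH2Cl2, 0 °C → rt
Reagents that add atoms: none
Why: Buffered Dess–Martin oxidation of a primary alcohol; the aldehyde has no α-hydrogen and cannot epimerise at C7.

**Step 14**
Reactants: 26 (1R,6R,7S,8R)-1,3,5,7,8-pentamethylbicyclo[4.2.0]octa-2,4-diene-7-carbaldehyde; 27 methyl 2-methyl-3-oxopentanoate
Product: 29 methyl 5-hydroxy-2,4-dimethyl-3-oxo-5-[(1R,6R,7S,8R)-1,3,5,7,8-pentamethylbicyclo[4.2.0]octa-2,4-dien-7-yl]pentanoate (mixture at chain C2, C4 and C5), via ketoester dianion 28 (not isolated)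
Conditions: 27, NaH, THF, 0 °C; n-BuLi, 0 °C; then 26, −78 °C; NH4Cl aq
Reagents that add atoms: none
Why: Aldol addition of the β-ketoester dianion (Huckin–Weiler dianion) through its γ-carbon to a non-enolisable aldehyde; the three new chain stereocentres are of no consequence because steps 15 and 16 remove them.

**Step 15**
Reactants: 29 methyl 5-hydroxy-2,4-dimethyl-3-oxo-5-[(1R,6R,7S,8R)-1,3,5,7,8-pentamethylbicyclo[4.2.0]octa-2,4-dien-7-yl]pentanoate
Product: 30 methyl 2,4-dimethyl-3,5-dioxo-5-[(1R,6R,7S,8R)-1,3,5,7,8-pentamethylbicyclo[4.2.0]octa-2,4-dien-7-yl]pentanoate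
Conditions: Dess–Martin periodinane, NaHCO3, CH2Cl2, rt
Reagents that add atoms: none
Why: Dess–Martin oxidation of the secondary alcohol to the β,δ-diketoester under neutral conditions that spare the diene.

**Step 16**
Reactants: 30 methyl 2,4-dimethyl-3,5-dioxo-5-[(1R,6R,7S,8R)-1,3,5,7,8-pentamethylbicyclo[4.2.0]octa-2,4-dien-7-yl]pentanoate
Product: 31 4-hydroxy-3,5-dimethyl-6-[(1R,6R,7S,8R)-1,3,5,7,8-pentamethylbicyclo[4.2.0]octa-2,4-dien-7-yl]-2H-pyran-2-one
Conditions: DBU, toluene, rt → 40 °C
Reagents that add atoms: none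
Why: Base-mediated lactonisation of a 3,5-diketoester (the δ-ketone enol oxygen attacks the ester) to the 4-hydroxy-2-pyrone, kept at or below 40 °C so that the ring fusion is not scrambled by 6π ring opening.

**Step 17**
Reactants: 31 4-hydroxy-3,5-dimethyl-6-[(1R,6R,7S,8R)-1,3,5,7,8-pentamethylbicyclo[4.2.0]octa-2,4-dien-7-yl]-2H-pyran-2-one
Product: 33 2-methoxy-3,5-dimethyl-6-[(1R,6R,7S,8R)-1,3,5,7,8-pentamethylbicyclo[4.2.0]octa-2,4-dien-7-yl]-4H-pyran-4-one, via hydroxypyrylium triflate 32 (not isolated)
Conditions: MeOTf (1.1 equiv), CH2Cl2, 0 °C → rt; then cold NaHCO3 aq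
Reagents that add atoms: methyl trifluoromethanesulfonate, COS(=O)(=O)C(F)(F)F
Why: O-methylation of the neutral hydroxy-α-pyrone at its lactone carbonyl oxygen by a hard methylating agent (Beak methylation), which after deprotonation gives the 2-methoxy-4-pyranone; no base is present, so the product stays protonated and is not methylated again.

**Step 18**
Reactants: 33 2-methoxy-3,5-dimethyl-6-[(1R,6R,7S,8R)-1,3,5,7,8-pentamethylbicyclo[4.2.0]octa-2,4-dien-7-yl]-4H-pyran-4-one
Product: 34 CNP0183511.1, 2-methoxy-3,5-dimethyl-6-[(1S,2R,3S,4R,5R,6R)-1,3,4,5,10-pentamethyl-7,8-dioxatricyclo[4.2.2.0(2,5)]dec-9-en-3-yl]-4H-pyran-4-one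
Conditions: O2, methylene blue, visible light, CH2Cl2, 0 °C
Reagents that add atoms: dioxygen, O=O
Why: Photosensitised singlet-oxygen [4+2] cycloaddition to the s-cis diene of ring B; oxygen should add to the convex face that carries only the C1 methyl and the C6 hydrogen, anti to the cyclobutane and its C7 pyrone, which sets C2 and C5, while the γ-pyrone is inert.

**Compound list**
1 | (E)-2-methylbut-2-en-1-ol | C/C=C(\C)CO | starting material
2 | tert-butyl{[(2E)-2-methylbut-2-en-1-yl]oxy}diphenylsilane | C/C=C(\C)CO[Si](c1ccccc1)(c1ccccc1)C(C)(C)C | intermediate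
3 | trichloroacetyl chloride | ClC(=O)C(Cl)(Cl)Cl | starting material
4 | dichloroketene | ClC(Cl)=C=O | intermediate
5 | rac-(3R,4S)-3-{[tert-butyl(diphenyl)silyl]oxymethyl}-2,2-dichloro-3,4-dimethylcyclobutan-1-one (3- and 4-methyls cis) | CC(C)(C)[Si](c1ccccc1)(c1ccccc1)OC[C@@]1(C)[C@H](C)C(=O)C1(Cl)Cl | intermediate
6 | rac-(3R,4S)-3-{[tert-butyl(diphenyl)silyl]oxymethyl}-2-chloro-3,4-dimethylcyclobutan-1-one (both C2 epimers) | CC(C)(C)[Si](c1ccccc1)(c1ccccc1)OC[C@@]1(C)[C@H](C)C(=O)C1Cl | intermediate
7 | rac-(2S,3R)-3-{[tert-butyl(diphenyl)silyl]oxymethyl}-2,3-dimethylcyclobutan-1-one (methyls cis) | CC(C)(C)[Si](c1ccccc1)(c1ccccc1)OC[C@@]1(C)[C@H](C)C(=O)C1 | intermediate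
8 | potassium rac-(3R,4S)-3-{[tert-butyl(diphenyl)silyl]oxymethyl}-3,4-dimethylcyclobut-1-en-1-olate | CC(C)(C)[Si](c1ccccc1)(c1ccccc1)OC[C@@]1(C)[C@H](C)C([O-])=C1.[K+] | intermediate
9 | rac-(3R,4S)-3-{[tert-butyl(diphenyl)silyl]oxymethyl}-3,4-dimethylcyclobut-1-en-1-yl trifluoromethanesulfonate | CC(C)(C)[Si](c1ccccc1)(c1ccccc1)OC[C@@]1(C)[C@H](C)C(OS(=O)(=O)C(F)(F)F)=C1 | intermediate
10 | rac-tert-butyl{[(1R,4R)-1,3,4-trimethylcyclobut-2-en-1-yl]methoxy}diphenylsilane | CC(C)(C)[Si](c1ccccc1)(c1ccccc1)OC[C@@]1(C)[C@H](C)C(C)=C1 | intermediate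
11 | rac-[(1R,4R)-1,3,4-trimethylcyclobut-2-en-1-yl]methanol | OC[C@@]1(C)[C@H](C)C(C)=C1 | intermediate
12 | rac-(1R,4R)-1,3,4-trimethylcyclobut-2-ene-1-carbaldehyde | O=C[C@@]1(C)[C@H](C)C(C)=C1 | intermediate
13 | rac-(1R,4R)-1,3,4-trimethylcyclobut-2-ene-1-carboxylic acid | OC(=O)[C@@]1(C)[C@H](C)C(C)=C1 | intermediate
14 | (4S)-4-benzyl-1,3-oxazolidin-2-one | O=C1N[C@@H](Cc2ccccc2)CO1 | starting material
15 | rac-(1R,4R)-1,3,4-trimethylcyclobut-2-ene-1-carbonyl chloride | ClC(=O)[C@@]1(C)[C@H](C)C(C)=C1 | intermediate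
16 | lithium (4S)-4-benzyl-2-oxo-1,3-oxazolidin-3-ide | [Li+].O=C1[N-][C@@H](Cc2ccccc2)CO1 | intermediate
17 | (4S)-4-benzyl-3-[(1R,4R)-1,3,4-trimethylcyclobut-2-ene-1-carbonyl]-1,3-oxazolidin-2-one | O=C1OC[C@H](Cc2ccccc2)N1C(=O)[C@@]1(C)[C@H](C)C(C)=C1 | intermediate
18 | lithium (1R,4R)-1,3,4-trimethylcyclobut-2-ene-1-carboperoxoate | [Li+].[O-]OC(=O)[C@@]1(C)[C@H](C)C(C)=C1 | intermediate
19 | (1R,4R)-1,3,4-trimethylcyclobut-2-ene-1-carboxylic acid | OC(=O)[C@@]1(C)[C@H](C)C(C)=C1 | intermediate
20 | methyl (1R,4R)-1,3,4-trimethylcyclobut-2-ene-1-carboxylate (1- and 4-methyls cis) | COC(=O)[C@@]1(C)[C@H](C)C(C)=C1 | intermediate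
21 | propyne | CC#C | starting material
22 | 2,4-dimethyl-1-rhodacyclopenta-2,4-diene cation, [Rh(H8-BINAP)(C6H8)]BF4 (bisphosphine and BF4 left out of the SMILES) | CC1=CC(C)=C[Rh+]1 | intermediate
23 | rhodacycloheptadiene cation, [Rh(H8-BINAP)(C15H22O2)]BF4, rhodium bonded to C6 and C5 of the future core (bisphosphine and BF4 left out of the SMILES) | COC(=O)[C@@]1(C)[C@H](C)[C@@]2(C)C=C(C)C=C(C)[Rh+][C@@H]12 | intermediate
24 | methyl (1R,6R,7S,8R)-1,3,5,7,8-pentamethylbicyclo[4.2.0]octa-2,4-diene-7-carboxylate | COC(=O)[C@@]1(C)[C@H](C)[C@@]2(C)C=C(C)C=C(C)[C@@H]12 | intermediate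
25 | [(1R,6R,7S,8R)-1,3,5,7,8-pentamethylbicyclo[4.2.0]octa-2,4-dien-7-yl]methanol | OC[C@@]1(C)[C@H](C)[C@@]2(C)C=C(C)C=C(C)[C@@H]12 | intermediate
26 | (1R,6R,7S,8R)-1,3,5,7,8-pentamethylbicyclo[4.2.0]octa-2,4-diene-7-carbaldehyde | O=C[C@@]1(C)[C@H](C)[C@@]2(C)C=C(C)C=C(C)[C@@H]12 | intermediate
27 | methyl 2-methyl-3-oxopentanoate | CCC(=O)C(C)C(=O)OC | starting material
28 | sodium lithium dianion of methyl 2-methyl-3-oxopentanoate (dienediolate form) | [Na+].[Li+].CC=C([O-])C(C)=C([O-])OC | intermediate
29 | methyl 5-hydroxy-2,4-dimethyl-3-oxo-5-[(1R,6R,7S,8R)-1,3,5,7,8-pentamethylbicyclo[4.2.0]octa-2,4-dien-7-yl]pentanoate (mixture at chain C2, C4, C5) | COC(=O)C(C)C(=O)C(C)C(O)[C@@]1(C)[C@H](C)[C@@]2(C)C=C(C)C=C(C)[C@@H]12 | intermediate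
30 | methyl 2,4-dimethyl-3,5-dioxo-5-[(1R,6R,7S,8R)-1,3,5,7,8-pentamethylbicyclo[4.2.0]octa-2,4-dien-7-yl]pentanoate | COC(=O)C(C)C(=O)C(C)C(=O)[C@@]1(C)[C@H](C)[C@@]2(C)C=C(C)C=C(C)[C@@H]12 | intermediate
31 | 4-hydroxy-3,5-dimethyl-6-[(1R,6R,7S,8R)-1,3,5,7,8-pentamethylbicyclo[4.2.0]octa-2,4-dien-7-yl]-2H-pyran-2-one | O=c1oc([C@@]2(C)[C@H](C)[C@@]3(C)C=C(C)C=C(C)[C@@H]23)c(C)c(O)c1C | intermediate
32 | 4-hydroxy-2-methoxy-3,5-dimethyl-6-[(1R,6R,7S,8R)-1,3,5,7,8-pentamethylbicyclo[4.2.0]octa-2,4-dien-7-yl]pyrylium trifluoromethanesulfonate | COc1[o+]c([C@@]2(C)[C@H](C)[C@@]3(C)C=C(C)C=C(C)[C@@H]23)c(C)c(O)c1C.[O-]S(=O)(=O)C(F)(F)F | intermediate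
33 | 2-methoxy-3,5-dimethyl-6-[(1R,6R,7S,8R)-1,3,5,7,8-pentamethylbicyclo[4.2.0]octa-2,4-dien-7-yl]-4H-pyran-4-one | COc1oc([C@@]2(C)[C@H](C)[C@@]3(C)C=C(C)C=C(C)[C@@H]23)c(C)c(=O)c1C | intermediate
34 | CNP0183511.1, 2-methoxy-3,5-dimethyl-6-[(1S,2R,3S,4R,5R,6R)-1,3,4,5,10-pentamethyl-7,8-dioxatricyclo[4.2.2.0(2,5)]dec-9-en-3-yl]-4H-pyran-4-one (O–O bridge anti to the cyclobutane) | COc1oc([C@@]2(C)[C@H](C)[C@@]3(C)[C@@H]4OO[C@@](C)(C=C4C)[C@@H]23)c(C)c(=O)c1C | target

**Totals**
Total step count: 18. Longest linear sequence: 18 steps (1 → 34).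

**Steps most likely to fail**

Step 11 (proposed new method). The risk lies in selectivity on the metal. Propyne may cyclotrimerise to trimethylbenzenes faster than the cyclobutene inserts. The two alkynes may pair head to head. The alkene may insert in the other sense or on its methyl face. The fallback uses known chemistry, sets out from 20 and returns at 24. Commercial 2,4-dimethylthiophene is oxidised with dimethyldioxirane (acetone, 0 °C) to 2,4-dimethylthiophene 1,1-dioxide F1. Heating F1 with 20 (toluene, 70–90 °C) should give, by inverse-electron-demand Diels–Alder addition to the strained alkene on its ester/H face, the bridged sulfone methyl 1,3,4,5,7-pentamethyl-9-thiatricyclo[4.2.1.0(2,5)]non-7-ene-3-carboxylate 9,9-dioxide F2. F2 should lose SO2 by cheletropic extrusion under the same conditions to give 24. The methyl-bearing diene terminus should bond to the unsubstituted alkene carbon for steric reasons, which gives the same C2(H)=C3(Me)–C4(H)=C5(Me) pattern.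

Step 8. The two imide diastereomers may co-elute and not differ in crystallinity, or acylation by the hindered acid chloride may stall. The fallback sets out from 13 and returns at 19 by classical resolution instead of a covalent auxiliary. Racemic acid 13 is combined with (S)-1-phenylethylamine and the diastereomeric salts are fractionally crystallised (acetone or EtOAc/hexane). The salt of the wanted acid, (S)-1-phenylethylammonium (1R,4R)-1,3,4-trimethylcyclobut-2-ene-1-carboxylate F3, is taken from the crystals or from the mother liquor, as the case may be. It is acidified (HCl aq) to give 19, with the configuration to be secured by X-ray analysis of the salt.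

Step 2. The ketene may be lost to oligomerisation or to attack at the ether oxygen (zwitterionic Claisen-type path) before the hindered trisubstituted alkene adds. ZnCl2 may also ionise the allylic ether. The fallback sets out from 2 and returns at 7, skipping 5 and 6, by a keteniminium [2+2] cycloaddition. N,N-Dimethylacetamide, Tf2O and 2,6-di-tert-butyl-4-methylpyridine in ClCH2CH2Cl at reflux generate the N,N-dimethylketeniminium triflate. This should add to 2 with the same regiochemistry (iminium carbon to the CHMe carbon) and with retention of the alkene geometry to give rac-N-{(2S,3R)-3-{[tert-butyl(diphenyl)silyl]oxymethyl}-2,3-dimethylcyclobutylidene}-N-methylmethanaminium trifluoromethanesulfonate F4. Hydrolysis with NaHCO3 aq gives 7.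

**Further compounds**
F1 | step 11 | 2,4-dimethylthiophene 1,1-dioxide | CC1=CC(C)=CS1(=O)=O
F2 | step 11 | methyl 1,3,4,5,7-pentamethyl-9-thiatricyclo[4.2.1.0(2,5)]non-7-ene-3-carboxylate 9,9-dioxide (cyclobutane centres as in 20, sulfone bridge drawn anti to the cyclobutane) | COC(=O)[C@@]1(C)[C@H](C)[C@@]2(C)[C@@H]3S(=O)(=O)[C@@](C)(C=C3C)[C@@H]12
F3 | step 8 | (S)-1-phenylethylammonium (1R,4R)-1,3,4-trimethylcyclobut-2-ene-1-carboxylate | C[C@H]([NH3+])c1ccccc1.[O-]C(=O)[C@@]1(C)[C@H](C)C(C)=C1
F4 | step 2 | rac-N-{(2S,3R)-3-{[tert-butyl(diphenyl)silyl]oxymethyl}-2,3-dimethylcyclobutylidene}-N-methylmethanaminium trifluoromethanesulfonate | CC(C)(C)[Si](c1ccccc1)(c1ccccc1)OC[C@@]1(C)[C@H](C)C(=[N+](C)C)C1.[O-]S(=O)(=O)C(F)(F)F
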